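**Retrosynthetic overview**
1. Feature: in ring A the neighbouring carbons C8a and C4a carry O1 and the C4 acyl carbon, and C4a lies next to oxygenated C5. A 3-alkoxyaryne leaves this pattern when an oxygen nucleophile adds to its remote carbon and the anion beside the alkoxy group is acylated.
2. The C8 acid chain goes back, through decarboxylation and deallylation, to a malonate 1,6-adduct of the para-quinone methide C5=O/C8=CHPh. That comes from a C8 benzhydrol (formylation, PhMgBr) by way of its sulfone.
3. The C6 prenyl group goes back by an aromatic Claisen shift to the O5 1,1-dimethylallyl ether, and free O5 to selective BCl3 cleavage of the 5,7-dimethyl ether.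
4. Ring C is cut at O1–C8a and C4–C4a into 3,5-dimethoxybenzyne (from 3,5-dimethoxyphenol) and the silyl-masked syn-(2R,3S) hydroxy ester (enzymatic dynamic reduction), which brings in C2 and C3.
5. Ring order: ring A is bought, ring C is closed in the key step, the phenyl ring is bought.

Key step: step 6

Assumption: the sense of induction in step 14 cannot be derived for this unsymmetrical quinone methide. The pseudoenantiomer of the cinchona salt with which the benzylic centre comes out R is fixed in a first screen, and the route is written for it.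
Remark: the C2 and C3 methyl groups of 13 and of all later chromanones are cis, the less stable arrangement. After step 6, carbonate is therefore used only at −30 °C, and nothing more basic than morpholine is used at room temperature or above.

**Step 1**
Reactants: 1 3,5-dimethoxyphenol
Product: 2 2-bromo-3,5-dimethoxyphenol
Conditions: NBS (1.0 equiv), CH2Cl2, −78 °C to 0 °C
Reagents that add atoms: N-bromosuccinimide, O=C1CCC(=O)N1Br
Why: Electrophilic aromatic bromination: in a non-polar solvent at low temperature NBS, held by a hydrogen bond to the phenol OH, should deliver bromine mainly to C2 (ortho to OH, para to a methoxy group), and the C4 bromide that may accompany 2 is removed by chromatography.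

**Step 2**
Reactants: 2 2-bromo-3,5-dimethoxyphenol
Product: 3 (2-bromo-3,5-dimethoxyphenoxy)trimethylsilane
Conditions: (Me3Si)2NH, THF, 65 °C; evaporate
Reagents that add atoms: hexamethyldisilazane, C[Si](C)(C)N[Si](C)(C)C
Why: Silylation of a phenol by HMDS needs no added base and gives off only ammonia, so 3 is obtained dry by evaporation and is ready for the lithiation.

**Step 3**
Reactants: 3 (2-bromo-3,5-dimethoxyphenoxy)trimethylsilane
Product: 6 3,5-dimethoxy-2-(trimethylsilyl)phenyl trifluoromethanesulfonate, via aryllithium 4 (not isolated), via lithium silylphenoxide 5 (not isolated)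
Conditions: n-BuLi, THF, −78 °C; then Tf2O, −78 °C to 0 °C
Reagents that add atoms: trifluoromethanesulfonic anhydride, O=S(=O)(OS(=O)(=O)C(F)(F)F)C(F)(F)F
Why: Bromine–lithium exchange gives 4, its carbanion takes the silyl group from the neighbouring oxygen (retro-Brook 1,3 O-to-C shift) to give 5, and triflation of that phenoxide completes the standard construction of an ortho-silylaryl triflate.

**Step 4**
Reactants: 7 methyl 2-methyl-3-oxobutanoate (racemic)
Product: 8 methyl (2R,3S)-3-hydroxy-2-methylbutanoate
Conditions: syn-(2R,3S)-selective ketoreductase from a commercial panel, NADP+ (cat.), i-PrOH, phosphate buffer pH 7, 30 °C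
Reagents that add atoms: none
Why: Dynamic reductive kinetic resolution: C2 of 7 racemises through the enol in the buffer while the enzyme accepts only the (2R) keto ester and delivers hydride to one face of the ketone, which sets C2 as R and C3 as S (syn), a selectivity known for this keto ester among yeast-type and engineered reductases.

**Step 5**
Reactants: 8 methyl (2R,3S)-3-hydroxy-2-methylbutanoate
Product: 9 methyl (2R,3S)-2-methyl-3-(trimethylsilyloxy)butanoate
Conditions: TMSCl, imidazole, CH2Cl2, 0 °C; distil
Reagents that add atoms: chlorotrimethylsilane, C[Si](C)(C)Cl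
Why: Standard O-silylation removes the only exchangeable proton of the nucleophile and gives a distillable, rigorously dry alkoxide precursor without touching C2 or C3.

**Step 6**
Reactants: 6 3,5-dimethoxy-2-(trimethylsilyl)phenyl trifluoromethanesulfonate; 9 methyl (2R,3S)-2-methyl-3-(trimethylsilyloxy)butanoate
Product: 13 (2S,3R)-5,7-dimethoxy-2,3-dimethylchroman-4-one, via 3,5-dimethoxybenzyne 10 (not isolated), via cesium alkoxide 11 (not isolated), via arylcesium 12 (not isolated)
Conditions: 6 (1.1 equiv), 9 (1.0 equiv), flame-dried CsF (1.1 equiv, equimolar with 6), 18-crown-6, THF (dilute), 0 °C to rt; then AcOH, −20 °C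
Reagents that add atoms: none
Why: Proposed new method: fluoride, and later the methoxide that the reaction itself releases, strips silicon from both partners, so that aryne 10 (triple bond C4a–C8a) and alkoxide 11 are freed slowly and in step in a medium without any acidic proton; 11 adds to C8a, the aryl anion 12 at C4a attacks the ester carbonyl and methoxide leaves, which forms O1–C8a and C4–C4a. The closest known reaction type is aryne insertion with acyl transfer under CsF, as in the xanthone synthesis from methyl salicylates and the chromanone synthesis from unsaturated acids, whereas an aliphatic beta-oxy ester has not served as the partner. Ring C closes in the 6-exo-trig mode. No stereocentre is made: the carbinol C–O bond of 9 is never broken and the carbon next to the ester is not deprotonated, so (2R,3S)-9 maps onto (2S,3R)-13 with the two methyl groups cis. The step needs attack at C8a only, and the C5 methoxy group secures this because it distorts the aryne and stabilises inductively the charge that builds up at C4a beside it. Acylation must outrun protonation, which THF in place of MeCN and the silyl-masked hydroxyl secure, and C3 must survive, for which CsF is kept equimolar with 6 so that each methoxide is used up in desilylating 6 or 9 and ends as MeOSiMe3, leaving only CsOTf in the flask when AcOH is added.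

**Step 7**
Reactants: 13 (2S,3R)-5,7-dimethoxy-2,3-dimethylchroman-4-one
Product: 15 (2S,3R)-5-hydroxy-7-methoxy-2,3-dimethylchroman-4-one, via dichloroboron aryloxide 14 (not isolated)
Conditions: BCl3 (1.2 equiv), CH2Cl2, −78 °C to 0 °C; then H2O
Reagents that add atoms: none
Why: Chelation-directed aryl methyl ether cleavage: BCl3 is held between the C4 carbonyl oxygen and the peri O5, chloride takes only that methyl group to give 14, the C7 ether has no such anchor, and the base-free medium leaves C3 untouched.

**Step 8**
Reactants: 16 2-methylbut-3-en-2-ol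
Product: 17 tert-butyl (2-methylbut-3-en-2-yl) carbonate
Conditions: n-BuLi, THF, 0 °C; then Boc2O, 0 °C to rt
Reagents that add atoms: di-tert-butyl dicarbonate, CC(C)(C)OC(=O)OC(=O)OC(C)(C)C
Why: Acylation of the lithium alkoxide of a tertiary allylic alcohol with Boc2O is the usual way to this mixed carbonate.

**Step 9**
Reactants: 15 (2S,3R)-5-hydroxy-7-methoxy-2,3-dimethylchroman-4-one; 17 tert-butyl (2-methylbut-3-en-2-yl) carbonate
Product: 18 (2S,3R)-7-methoxy-2,3-dimethyl-5-[(2-methylbut-3-en-2-yl)oxy]chroman-4-one
Conditions: Pd(PPh3)4 (5 mol %), THF, 0 °C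
Reagents that add atoms: none
Why: Decarboxylative Tsuji–Trost O-allylation: zerovalent palladium ionises 17, the tert-butoxide set free takes the phenol proton, and the phenoxide attacks the more substituted end of the 1,1-dimethylallyl palladium cation under kinetic control, as known for the reverse prenylation of phenols, in a medium that never holds free base so that C3 is safe.

**Step 10**
Reactants: 18 (2S,3R)-7-methoxy-2,3-dimethyl-5-[(2-methylbut-3-en-2-yl)oxy]chroman-4-one
Product: 19 (2S,3R)-5-hydroxy-7-methoxy-2,3-dimethyl-6-(3-methylbut-2-enyl)chroman-4-one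
Conditions: toluene, 110 °C
Reagents that add atoms: none
Why: Aromatic Claisen rearrangement: the [3,3] shift can end only at C6 because the other ortho carbon C4a is substituted, the allyl inversion turns the 1,1-dimethylallyl group into a linear prenyl group, and rearomatisation restores the hydrogen-bonded C5 phenol.

**Step 11**
Reactants: 19 (2S,3R)-5-hydroxy-7-methoxy-2,3-dimethyl-6-(3-methylbut-2-enyl)chroman-4-one
Product: 21 (2S,3R)-5-hydroxy-7-methoxy-2,3-dimethyl-6-(3-methylbut-2-enyl)-4-oxochroman-8-carbaldehyde, via iminium salt 20 (not isolated)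
Conditions: POCl3, DMF, 0 °C to rt; then aq. NaOAc, 0 °C
Reagents that add atoms: N,N-dimethylformamide, CN(C)C=O; water, O
Why: Vilsmeier–Haack formylation: C8 is the only free position of ring A and is ortho to O7 and O1, para to O5 and meta to the acyl group, whereas the chloroiminium ion is too weak an electrophile for the isolated prenyl alkene, and buffered hydrolysis of 20 gives the aldehyde.

**Step 12**
Reactants: 21 (2S,3R)-5-hydroxy-7-methoxy-2,3-dimethyl-6-(3-methylbut-2-enyl)-4-oxochroman-8-carbaldehyde
Product: 22 (2S,3R)-5-hydroxy-8-[hydroxy(phenyl)methyl]-7-methoxy-2,3-dimethyl-6-(3-methylbut-2-enyl)chroman-4-one (both carbinol epimers; used crude)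
Conditions: PhMgBr (2.3 equiv), THF, −78 °C to −40 °C; then aq. NH4Cl
Reagents that add atoms: phenylmagnesium bromide, Br[Mg]c1ccccc1
Why: Grignard 1,2-addition: the first equivalent makes the magnesium phenoxide, which chelates C4=O and shuts that ketone off from addition and enolisation, the second adds to the aldehyde, and the new carbinol centre forms without control but is erased in step 14.

**Step 13**
Reactants: 22 (2S,3R)-5-hydroxy-8-[hydroxy(phenyl)methyl]-7-methoxy-2,3-dimethyl-6-(3-methylbut-2-enyl)chroman-4-one
Product: 23 (2S,3R)-5-hydroxy-7-methoxy-2,3-dimethyl-6-(3-methylbut-2-enyl)-8-[phenyl(4-methylphenylsulfonyl)methyl]chroman-4-one (both epimers)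
Conditions: p-TolSO2H, CH2Cl2, 0 °C to rt
Reagents that add atoms: p-toluenesulfinic acid, Cc1ccc(cc1)S(=O)O
Why: SN1-type substitution: the sulfinic acid is acidic enough to ionise this triply oxygen-stabilised benzhydrol but too weak to cyclise the prenyl phenol, and reversible capture ends at sulfur in the stable sulfone, the established storable precursor of a quinone methide.

**Step 14**
Reactants: 23 (2S,3R)-5-hydroxy-7-methoxy-2,3-dimethyl-6-(3-methylbut-2-enyl)-8-[phenyl(4-methylphenylsulfonyl)methyl]chroman-4-one; 24 diallyl malonate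
Product: 26 diallyl 2-{(R)-[(2S,3R)-5-hydroxy-7-methoxy-2,3-dimethyl-6-(3-methylbut-2-enyl)-4-oxochroman-8-yl](phenyl)methyl}malonate, via para-quinone methide 25 (not isolated)
Conditions: N-(9-anthracenylmethyl)cinchoninium or N-(9-anthracenylmethyl)cinchonidinium bromide (10 mol %; the salt of the handedness required for 26), Cs2CO3, toluene, −30 °C
Reagents that add atoms: none
Why: Base-induced 1,6-elimination of sulfinate from the phenoxide gives 25 and the chiral ammonium malonate enolate adds to its exocyclic carbon (asymmetric phase-transfer 1,6-conjugate addition of malonates to para-quinone methides, driven by rearomatisation), the cation shielding one face so that the benzylic centre is set as R, while both sulfone epimers and both alkene geometries of 25 converge because sulfinate addition is reversible, and the minor epimer is a diastereomer that chromatography removes.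

**Step 15**
Reactants: 26 diallyl 2-{(R)-[(2S,3R)-5-hydroxy-7-methoxy-2,3-dimethyl-6-(3-methylbut-2-enyl)-4-oxochroman-8-yl](phenyl)methyl}malonate
Product: 27 2-{(R)-[(2S,3R)-5-hydroxy-7-methoxy-2,3-dimethyl-6-(3-methylbut-2-enyl)-4-oxochroman-8-yl](phenyl)methyl}malonic acid
Conditions: Pd(PPh3)4 (5 mol %), morpholine (2.2 equiv), THF, rt; then cold aq. KHSO4
Reagents that add atoms: none
Why: Tsuji–Trost deallylation: zerovalent palladium ionises both allyl esters and morpholine carries the allyl groups away at room temperature, each turnover freeing a carboxylic acid that buffers the amine, so the prenyl alkene, the phenol and both ring C stereocentres are spared.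

**Step 16**
Reactants: 27 2-{(R)-[(2S,3R)-5-hydroxy-7-methoxy-2,3-dimethyl-6-(3-methylbut-2-enyl)-4-oxochroman-8-yl](phenyl)methyl}malonic acid
Product: 28 (3R)-3-[(2S,3R)-5-hydroxy-7-methoxy-2,3-dimethyl-6-(3-methylbut-2-enyl)-4-oxochroman-8-yl]-3-phenylpropanoic acid
Conditions: Cu2O (10 mol %), MeCN, 80 °C
Reagents that add atoms: none
Why: Decarboxylation of a monosubstituted malonic acid through the cyclic enediol pathway, catalysed by Cu2O in MeCN well below the temperature of the uncatalysed reaction, turns the malonyl carbon into CH2 and involves none of the three stereocentres.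

**Compound list**
1 | 3,5-dimethoxyphenol | COc1cc(O)cc(OC)c1 | starting material
2 | 2-bromo-3,5-dimethoxyphenol | COc1cc(O)c(Br)c(OC)c1 | intermediate
3 | (2-bromo-3,5-dimethoxyphenoxy)trimethylsilane | COc1cc(O[Si](C)(C)C)c(Br)c(OC)c1 | intermediate
4 | [2,4-dimethoxy-6-(trimethylsilyloxy)phenyl]lithium | COc1cc(O[Si](C)(C)C)c([Li])c(OC)c1 | intermediate
5 | lithium 3,5-dimethoxy-2-(trimethylsilyl)phenoxide | COc1cc([O-])c([Si](C)(C)C)c(OC)c1.[Li+] | intermediate
6 | 3,5-dimethoxy-2-(trimethylsilyl)phenyl trifluoromethanesulfonate | COc1cc(OC)c([Si](C)(C)C)c(OS(=O)(=O)C(F)(F)F)c1 | intermediate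
7 | methyl 2-methyl-3-oxobutanoate (racemic) | CC(=O)C(C)C(=O)OC | starting material
8 | methyl (2R,3S)-3-hydroxy-2-methylbutanoate | O[C@@H](C)[C@@H](C)C(=O)OC | intermediate
9 | methyl (2R,3S)-2-methyl-3-(trimethylsilyloxy)butanoate | C[Si](C)(C)O[C@@H](C)[C@@H](C)C(=O)OC | intermediate
10 | 3,5-dimethoxybenzyne | COC1=CC(OC)=CC#C1 | intermediate
11 | cesium (2S,3R)-4-methoxy-3-methyl-4-oxobutan-2-olate (alkoxide of 8) | [Cs+].[O-][C@@H](C)[C@@H](C)C(=O)OC | intermediate
12 | methyl (2R,3S)-3-(2-cesio-3,5-dimethoxyphenoxy)-2-methylbutanoate | COc1cc(OC)c([Cs])c(c1)O[C@@H](C)[C@@H](C)C(=O)OC | intermediate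
13 | (2S,3R)-5,7-dimethoxy-2,3-dimethylchroman-4-one | COc1cc(OC)c2c(c1)O[C@@H](C)[C@@H](C)C2=O | intermediate
14 | (2S,3R)-5-(dichloroboryloxy)-7-methoxy-2,3-dimethylchroman-4-one | COc1cc(OB(Cl)Cl)c2c(c1)O[C@@H](C)[C@@H](C)C2=O | intermediate
15 | (2S,3R)-5-hydroxy-7-methoxy-2,3-dimethylchroman-4-one | COc1cc(O)c2c(c1)O[C@@H](C)[C@@H](C)C2=O | intermediate
16 | 2-methylbut-3-en-2-ol | C=CC(C)(C)O | starting material
17 | tert-butyl (2-methylbut-3-en-2-yl) carbonate | C=CC(C)(C)OC(=O)OC(C)(C)C | intermediate
18 | (2S,3R)-7-methoxy-2,3-dimethyl-5-[(2-methylbut-3-en-2-yl)oxy]chroman-4-one | COc1cc(OC(C)(C)C=C)c2c(c1)O[C@@H](C)[C@@H](C)C2=O | intermediate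
19 | (2S,3R)-5-hydroxy-7-methoxy-2,3-dimethyl-6-(3-methylbut-2-enyl)chroman-4-one | COc1c(CC=C(C)C)c(O)c2c(c1)O[C@@H](C)[C@@H](C)C2=O | intermediate
20 | C8 (dimethyliminio)methyl derivative of 19, dichlorophosphate salt | COc1c(CC=C(C)C)c(O)c2c(c1C=[N+](C)C)O[C@@H](C)[C@@H](C)C2=O.[O-]P(=O)(Cl)Cl | intermediate
21 | (2S,3R)-5-hydroxy-7-methoxy-2,3-dimethyl-6-(3-methylbut-2-enyl)-4-oxochroman-8-carbaldehyde | COc1c(CC=C(C)C)c(O)c2c(c1C=O)O[C@@H](C)[C@@H](C)C2=O | intermediate
22 | (2S,3R)-5-hydroxy-8-[hydroxy(phenyl)methyl]-7-methoxy-2,3-dimethyl-6-(3-methylbut-2-enyl)chroman-4-one, both carbinol epimers | COc1c(CC=C(C)C)c(O)c2c(c1C(O)c1ccccc1)O[C@@H](C)[C@@H](C)C2=O | intermediate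
23 | (2S,3R)-5-hydroxy-7-methoxy-2,3-dimethyl-6-(3-methylbut-2-enyl)-8-[phenyl(4-methylphenylsulfonyl)methyl]chroman-4-one, both epimers | COc1c(CC=C(C)C)c(O)c2c(c1C(c1ccccc1)S(=O)(=O)c1ccc(C)cc1)O[C@@H](C)[C@@H](C)C2=O | intermediate
24 | diallyl malonate | C=CCOC(=O)CC(=O)OCC=C | starting material
25 | (2S,3R)-8-benzylidene-7-methoxy-2,3-dimethyl-6-(3-methylbut-2-enyl)-2,3-dihydrochromene-4,5(8H)-dione, either alkene geometry | COC1=C(CC=C(C)C)C(=O)C2=C(C1=Cc1ccccc1)O[C@@H](C)[C@@H](C)C2=O | intermediate
26 | diallyl 2-{(R)-[(2S,3R)-5-hydroxy-7-methoxy-2,3-dimethyl-6-(3-methylbut-2-enyl)-4-oxochroman-8-yl](phenyl)methyl}malonate | COc1c(CC=C(C)C)c(O)c2c(c1[C@H](C(C(=O)OCC=C)C(=O)OCC=C)c1ccccc1)O[C@@H](C)[C@@H](C)C2=O | intermediate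
27 | 2-{(R)-[(2S,3R)-5-hydroxy-7-methoxy-2,3-dimethyl-6-(3-methylbut-2-enyl)-4-oxochroman-8-yl](phenyl)methyl}malonic acid | COc1c(CC=C(C)C)c(O)c2c(c1[C@H](C(C(=O)O)C(=O)O)c1ccccc1)O[C@@H](C)[C@@H](C)C2=O | intermediate
28 | (3R)-3-[(2S,3R)-5-hydroxy-7-methoxy-2,3-dimethyl-6-(3-methylbut-2-enyl)-4-oxochroman-8-yl]-3-phenylpropanoic acid | COc1c(CC=C(C)C)c(O)c2c(c1[C@H](CC(=O)O)c1ccccc1)O[C@@H](C)[C@@H](C)C2=O | target

**Total step count:** 16
**Longest linear sequence:** 13 steps (steps 1, 2, 3, 6, 7 and 9 to 16)

**Steps most likely to fail**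

**Step 6.**
- What may go wrong: the aryl anion may be protonated before it acylates, for instance by internal transfer of the hydrogen next to the ester, after which aryloxide is lost by beta-elimination. The free alkoxide may exchange with the ester group of a second molecule. Any base left over may enolise the product, which epimerises C3 or opens ring C by a retro-oxa-Michael reaction.
- Fallback: it uses known chemistry and closes ring C by Friedel–Crafts acylation instead of aryne capture. It sets out from 1 and comes back to the route at 13.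
- Commercial methyl (R)-3-hydroxybutanoate is methylated by the Fráter–Seebach alkylation (LDA, 2 equiv, then MeI, THF, −78 °C) to the anti ester methyl (2R,3R)-3-hydroxy-2-methylbutanoate F1. Mitsunobu reaction of 1 with it (PPh3, DIAD, toluene, 0 °C) inverts the carbinol carbon and gives methyl (2R,3S)-3-(3,5-dimethoxyphenoxy)-2-methylbutanoate F2. Me3SnOH in 1,2-dichloroethane at 80 °C cleaves the ester without free base to (2R,3S)-3-(3,5-dimethoxyphenoxy)-2-methylbutanoic acid F3. (CF3CO)2O in CH2Cl2 at 0 °C then acylates either of the two equivalent ortho carbons and gives 13.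

**Step 14.**
- What may go wrong: the quinone methide is unsymmetrical, can adopt two alkene geometries and is tamed by two oxygen donors. The ion pair may therefore discriminate poorly between the faces, or addition may be sluggish and self-condensation may compete.
- Fallback: it sets the benzylic centre by rhodium-catalysed conjugate arylation. It sets out from 21 and comes back at 28.
- Wittig olefination of 21 with allyl (triphenylphosphoranylidene)acetate in toluene at 80 °C gives allyl (E)-3-[(2S,3R)-5-hydroxy-7-methoxy-2,3-dimethyl-6-(3-methylbut-2-enyl)-4-oxochroman-8-yl]acrylate F4. Hayashi–Miyaura addition of PhB(OH)2 follows, with a monovalent rhodium catalyst made from [RhCl(C2H4)2]2 and one enantiomer of a C2-symmetric chiral bicyclo[2.2.2]octadiene ligand (catalytic aq. KOH, dioxane, 40 °C). It gives allyl (3R)-3-[(2S,3R)-5-hydroxy-7-methoxy-2,3-dimethyl-6-(3-methylbut-2-enyl)-4-oxochroman-8-yl]-3-phenylpropanoate F5, the ligand enantiomer being chosen for the R centre. Pd(PPh3)4 and morpholine in THF at rt then free the acid 28.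

**Step 9.**
- What may go wrong: the C5 hydroxyl is locked in a hydrogen bond to C4=O and its phenoxide is a good leaving group. O-allylation may be slow, and palladium may re-ionise the tertiary ether so that it drifts to the linear O-prenyl ether.
- Fallback: it replaces the ether and Claisen relay by cross-coupling. It sets out from 15 and comes back at 19.
- Iodination of 15 with BnMe3NICl2 and CaCO3 in CH2Cl2/MeOH at rt goes ortho to the free hydroxyl on 5-hydroxy-7-alkoxy benzopyranones and gives (2S,3R)-5-hydroxy-6-iodo-7-methoxy-2,3-dimethylchroman-4-one F6. Stille coupling with tributyl(3-methylbut-2-enyl)stannane (Pd(PPh3)4, DMF, 80 °C) gives 19.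

**Further compounds**
F1 | step 6 | methyl (2R,3R)-3-hydroxy-2-methylbutanoate | O[C@H](C)[C@@H](C)C(=O)OC
F2 | step 6 | methyl (2R,3S)-3-(3,5-dimethoxyphenoxy)-2-methylbutanoate | COc1cc(OC)cc(c1)O[C@@H](C)[C@@H](C)C(=O)OC
F3 | step 6 | (2R,3S)-3-(3,5-dimethoxyphenoxy)-2-methylbutanoic acid | COc1cc(OC)cc(c1)O[C@@H](C)[C@@H](C)C(=O)O
F4 | step 14 | allyl (E)-3-[(2S,3R)-5-hydroxy-7-methoxy-2,3-dimethyl-6-(3-methylbut-2-enyl)-4-oxochroman-8-yl]acrylate | COc1c(CC=C(C)C)c(O)c2c(c1/C=C/C(=O)OCC=C)O[C@@H](C)[C@@H](C)C2=O
F5 | step 14 | allyl (3R)-3-[(2S,3R)-5-hydroxy-7-methoxy-2,3-dimethyl-6-(3-methylbut-2-enyl)-4-oxochroman-8-yl]-3-phenylpropanoate | COc1c(CC=C(C)C)c(O)c2c(c1[C@H](CC(=O)OCC=C)c1ccccc1)O[C@@H](C)[C@@H](C)C2=O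
F6 | step 9 | (2S,3R)-5-hydroxy-6-iodo-7-methoxy-2,3-dimethylchroman-4-one | COc1c(I)c(O)c2c(c1)O[C@@H](C)[C@@H](C)C2=O
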